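The spiro-dienone ring is made last, on a finished chiral cyclohexanone. Its spiro carbon, the C–OMe carbon on one side and the CH=C(OMe) unit on the other form a four-carbon unit that maps onto a methoxy(vinyl)ketene whose vinyl terminus is the cyclohexane carbon; the remaining C(=O)–CH pair maps onto an alkynyl ether, so the two 1,3-related ring oxygens come from ketene and ynol ether. In one operation the ketene, released from an α-methoxy-β,γ-unsaturated acid on an exocyclic alkene, adds tert-butoxyethyne [2+2]; the cyclobutenone opens (4π) and recloses (6π) to the spirocyclic dienone, setting the quaternary stereocentre. A methylative 1,3-carbonyl transposition then gives tatanan B.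

Key step: step 11

Assumption: the SMILES fixes six stereocentres but no axial chirality, so rotamers about the aryl–ring bonds are taken to equilibrate to the natural form.

Ar = 2,4,5-trimethoxyphenyl. From compound 14 on, "ring centres as in 12" means the five ring stereocentres keep the spatial arrangement of ketone 12.

Step 1
Reactants: 1 1-bromo-2,4,5-trimethoxybenzene; 2 tert-butyl acetate
Product: 3 tert-butyl 2-(2,4,5-trimethoxyphenyl)acetate
Conditions: LiN(SiMe3)2 (2.3 equiv), Pd2(dba)3 (1 mol %), P(t-Bu)3 (2 mol %), toluene, 23 °C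
Reagents that add atoms: none
Why: Palladium-catalysed α-arylation of an ester enolate (Buchwald–Hartwig type) joins the electron-rich aryl bromide to the lithium enolate of tert-butyl acetate, and excess base holds the product as its enolate so that it is not arylated twice.

Step 2
Reactants: 3 tert-butyl 2-(2,4,5-trimethoxyphenyl)acetate; 4 butanoyl chloride
Product: 5 tert-butyl 3-oxo-2-(2,4,5-trimethoxyphenyl)hexanoate
Conditions: LiN(SiMe3)2 (2.1 equiv), THF, −78 °C; then 4, −78 → 0 °C; aq. NH4Cl
Reagents that add atoms: none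
Why: Claisen-type C-acylation of the stabilised aryl acetate enolate with an acid chloride gives the α-aryl β-keto ester, whose racemic centre is erased later.

Step 3
Reactants: 5 tert-butyl 3-oxo-2-(2,4,5-trimethoxyphenyl)hexanoate; 6 (E)-but-2-enal
Product: 8 (5S,6S)-2-ethyl-5-methyl-6-(2,4,5-trimethoxyphenyl)cyclohex-2-en-1-one, via Michael adduct 7 (not isolated)
Conditions: (R)-α,α-bis[3,5-bis(trifluoromethyl)phenyl]prolinol trimethylsilyl ether (10 mol %), toluene, 0 → 23 °C; then p-TsOH·H2O (0.3 equiv), toluene, 80 °C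
Reagents that add atoms: none
Why: Iminium-catalysed Michael addition (Jørgensen–Hayashi catalyst) of the keto ester to the enal sets the methyl-bearing centre by attack on the face away from the diaryl(silyloxy)methyl group, and acid then drives intramolecular aldol condensation, tert-butyl ester cleavage and decarboxylation, leaving the aryl group equilibrated trans to the methyl group.

Step 4
Reactants: 8 (5S,6S)-2-ethyl-5-methyl-6-(2,4,5-trimethoxyphenyl)cyclohex-2-en-1-one
Product: 9 (5S,6S)-2-ethyl-1,5-dimethyl-6-(2,4,5-trimethoxyphenyl)cyclohex-2-en-1-ol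
Conditions: MeLi, CeCl3, THF, −78 °C; aq. NH4Cl
Reagents that add atoms: methyllithium, C[Li]
Why: Organocerium 1,2-addition (Imamoto conditions) puts the methyl group on the enone carbonyl without enolising the acidic α-aryl position, and the configuration of the new carbinol centre is irrelevant because it becomes sp2 in the next step.

Step 5
Reactants: 9 (5S,6S)-2-ethyl-1,5-dimethyl-6-(2,4,5-trimethoxyphenyl)cyclohex-2-en-1-ol
Product: 10 (4R,5S)-2-ethyl-3,5-dimethyl-4-(2,4,5-trimethoxyphenyl)cyclohex-2-en-1-one
Conditions: (C5H5NH)[CrO3Cl] (pyridinium chlorochromate, 2 equiv), 4 Å molecular sieves, CH2Cl2, 23 °C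
Reagents that add atoms: pyridinium chlorochromate, [O-][Cr](=O)(=O)Cl.c1cc[nH+]cc1
Why: Dauben–Babler oxidative 1,3-transposition (chromate ester, [3,3] shift, oxidation) moves the oxygen to the former alkene terminus and gives the β-methyl enone with the aryl carbon now in the γ position, both existing stereocentres being untouched.

Step 6
Reactants: 10 (4R,5S)-2-ethyl-3,5-dimethyl-4-(2,4,5-trimethoxyphenyl)cyclohex-2-en-1-one
Product: 11 (2R,3R,4R,5S)-2-ethyl-3,5-dimethyl-4-(2,4,5-trimethoxyphenyl)cyclohexan-1-one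
Conditions: H2 (4 bar), Pd/C (10 %), EtOAc, 23 °C
Reagents that add atoms: none
Why: Heterogeneous syn-hydrogenation of the tetrasubstituted enone should deliver both hydrogens to the face opposite the allylic aryl group (pseudoaxial to avoid allylic strain with the vinylic methyl group), which sets the 2-ethyl and 3-methyl groups cis to each other and to the 4-aryl group.

Step 7
Reactants: 11 (2R,3R,4R,5S)-2-ethyl-3,5-dimethyl-4-(2,4,5-trimethoxyphenyl)cyclohexan-1-one; 1 1-bromo-2,4,5-trimethoxybenzene
Product: 12 (2R,3R,4S,5R,6R)-2-ethyl-3,5-dimethyl-4,6-bis(2,4,5-trimethoxyphenyl)cyclohexan-1-one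
Conditions: Pd2(dba)3 (1.5 mol %), XPhos (4 mol %), NaOt-Bu (1.3 equiv), toluene, 70 °C; aq. NH4Cl
Reagents that add atoms: none
Why: Palladium-catalysed ketone α-arylation (Buchwald–Hartwig type) takes place at the only α-methylene, the product rests as its benzylic enolate (which protects the ethyl-bearing centre from epimerisation), and protonation places the new aryl group equatorial, trans to the neighbouring methyl group.

Step 8
Reactants: 12 (2R,3R,4S,5R,6R)-2-ethyl-3,5-dimethyl-4,6-bis(2,4,5-trimethoxyphenyl)cyclohexan-1-one; 13 (Z)-1-bromo-2-ethoxyethene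
Product: 15 2-[2-ethyl-3,5-dimethyl-4,6-bis(2,4,5-trimethoxyphenyl)cyclohexylidene]acetaldehyde, via ethoxyvinyl carbinol 14 (not isolated)
Conditions: 13, t-BuLi (2 equiv), Et2O, −78 °C; CeCl3, THF, −78 °C; then 12, −78 → 0 °C; then 1 M HCl, THF, 0 °C
Reagents that add atoms: water, O
Why: Wollenberg two-carbon homologation: the small, weakly basic 2-ethoxyvinylcerium reagent adds 1,2 to the hindered enolisable ketone, and brief acid hydrolysis of the enol ether with allylic transposition gives the β,β-disubstituted enal (E/Z mixture, both used) without touching the ring centres.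

Step 9
Reactants: 15 2-[2-ethyl-3,5-dimethyl-4,6-bis(2,4,5-trimethoxyphenyl)cyclohexylidene]acetaldehyde
Product: 18 3-[2-ethyl-3,5-dimethyl-4,6-bis(2,4,5-trimethoxyphenyl)cyclohexylidene]-2-methoxypropanoic acid, via trichloromethyl carbinol silyl ether 16 (not isolated), via dichloro-oxirane 17 (not isolated)
Conditions: Me3SiCCl3 (1.5 equiv), n-Bu4N(OAc) (5 mol %), THF, 0 °C; then KOH (6 equiv), MeOH, 0 → 40 °C; 1 M HCl work-up
Reagents that add atoms: trimethyl(trichloromethyl)silane, C[Si](C)(C)C(Cl)(Cl)Cl; methanol, CO; potassium hydroxide, [K+].[OH-]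
Why: Acetate-catalysed trichloromethyl transfer consumes the γ-acidic enal before strong base is added, and the Jocic–Reeve reaction (gem-dichloro-oxirane opened by methoxide at the allylic carbon, acyl chloride hydrolysed) then gives the α-methoxy acid, whose uncontrolled new centre becomes sp2 in step 11.

Step 10
Reactants: 19 trichloroethene; 20 potassium tert-butoxide
Product: 23 tert-butoxyethyne, via dichlorovinyl ether 21 (not isolated), via lithium alkoxyethynide 22 (not isolated)
Conditions: THF, −78 → 23 °C; then n-BuLi (2.2 equiv), −78 → −40 °C; then H2O, −78 °C; used as a pentane solution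
Reagents that add atoms: none
Why: One-pot ynol ether synthesis of the Greene type: tert-butoxide adds to dichloroacetylene formed from trichloroethene, then dehydrochlorination and chlorine–lithium exchange give the lithium alkoxyethynide, which is protonated.

Step 11
Reactants: 18 3-[2-ethyl-3,5-dimethyl-4,6-bis(2,4,5-trimethoxyphenyl)cyclohexylidene]-2-methoxypropanoic acid; 23 tert-butoxyethyne
Product: 28 3-tert-butoxy-7-ethyl-4-methoxy-8,10-dimethyl-9,11-bis(2,4,5-trimethoxyphenyl)spiro[5.5]undeca-2,4-dien-1-one, via acid chloride 24 (not isolated), via methoxy(vinyl)ketene 25 (not isolated), via cyclobutenone 26 (not isolated), via dienylketene 27 (not isolated)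
Conditions: 1-chloro-N,N,2-trimethylprop-1-en-1-amine (1.2 equiv), CH2Cl2, 0 °C; then slow addition to 23 (3 equiv), Et3N (1.5 equiv), toluene, 0 → 23 °C; then 80 °C, dark
Reagents that add atoms: none
Why: Acid chloride 24, made under neutral conditions, is dehydrochlorinated by Et3N at its doubly activated α-carbon to methoxy(vinyl)ketene 25, which adds tert-butoxyethyne [2+2] to give cyclobutenone 26 (the nucleophilic CH terminus of the ynol ether bonds to the ketene carbonyl carbon, the oxygen-bearing carbon to the methoxy-bearing carbon); on warming, 26 opens by conrotatory 4π electrocyclisation to dienylketene 27, which closes by disrotatory thermal 6π electrocyclisation onto the fully substituted exocyclic alkene carbon. The closest known reaction types are the Danheiser benzannulation (vinylketene plus alkoxy- or siloxyalkyne) and the Moore rearrangement of 4-alkenyl-4-alkoxycyclobutenones, here stopped at the cyclohexa-2,4-dienone because the ring terminus carries no hydrogen. The transient four-membered ring closes by ketene–alkyne [2+2] cycloaddition and the six-membered dienone ring by 6π electrocyclisation. The only new stereocentre, the spiro carbon, is controlled by the cyclohexane chair: the axial C8 methyl group, 1,3 to the alkylidene carbon, blocks the axial face, so the ketene carbon bonds on the equatorial face and ends equatorial with CH= axial, as in the target. The step needs regioselectivity in the [2+2] (secured by the polarity of the ynol ether), inward rotation of the alkenyl group in the ring opening (secured by the outward preference of the C4 methoxy donor of 26) and the facial selectivity just described; both alkene isomers of 18 converge because the alkylidene carbon becomes sp3.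

Step 12
Reactants: 28 3-tert-butoxy-7-ethyl-4-methoxy-8,10-dimethyl-9,11-bis(2,4,5-trimethoxyphenyl)spiro[5.5]undeca-2,4-dien-1-one
Product: 29 tatanan B
Conditions: MeOTf (2 equiv), 2,6-di-tert-butyl-4-methylpyridine (3 equiv), CH2Cl2, −20 → 23 °C
Reagents that add atoms: methyl trifluoromethanesulfonate, COS(=O)(=O)C(F)(F)F
Why: O-methylation of the vinylogous ester carbonyl oxygen gives a 1-methoxy-3-tert-butoxycyclohexadienyl cation that should shed the tert-butyl group as 2-methylpropene at once, an alkylative 1,3-carbonyl transposition that fixes the methyl group on the oxygen next to the spiro carbon and leaves the cross-conjugated 2,5-dienone with no stereocentre touched.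

Compound list
1 | 1-bromo-2,4,5-trimethoxybenzene | COc1cc(OC)c(Br)cc1OC | starting material
2 | tert-butyl acetate | CC(=O)OC(C)(C)C | starting material
3 | tert-butyl 2-(2,4,5-trimethoxyphenyl)acetate | CC(C)(C)OC(=O)Cc1cc(OC)c(OC)cc1OC | intermediate
4 | butanoyl chloride | CCCC(=O)Cl | starting material
5 | tert-butyl 3-oxo-2-(2,4,5-trimethoxyphenyl)hexanoate (racemic) | CCCC(=O)C(c1cc(OC)c(OC)cc1OC)C(=O)OC(C)(C)C | intermediate
6 | (E)-but-2-enal | C/C=C/C=O | starting material
7 | tert-butyl (3S)-2-butanoyl-3-methyl-5-oxo-2-(2,4,5-trimethoxyphenyl)pentanoate (both C2 epimers) | O=CC[C@H](C)C(c1cc(OC)c(OC)cc1OC)(C(=O)CCC)C(=O)OC(C)(C)C | intermediate (not isolated)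
8 | (5S,6S)-2-ethyl-5-methyl-6-(2,4,5-trimethoxyphenyl)cyclohex-2-en-1-one (aryl trans to methyl) | CCC1=CC[C@H](C)[C@@H](c2cc(OC)c(OC)cc2OC)C1=O | intermediate
9 | (5S,6S)-2-ethyl-1,5-dimethyl-6-(2,4,5-trimethoxyphenyl)cyclohex-2-en-1-ol (both C1 epimers) | CCC1=CC[C@H](C)[C@@H](c2cc(OC)c(OC)cc2OC)C1(C)O | intermediate
10 | (4R,5S)-2-ethyl-3,5-dimethyl-4-(2,4,5-trimethoxyphenyl)cyclohex-2-en-1-one (4-aryl trans to 5-methyl) | CCC1=C(C)[C@H](c2cc(OC)c(OC)cc2OC)[C@@H](C)CC1=O | intermediate
11 | (2R,3R,4R,5S)-2-ethyl-3,5-dimethyl-4-(2,4,5-trimethoxyphenyl)cyclohexan-1-one (2-ethyl, 3-methyl and 4-aryl cis; 5-methyl trans) | CC[C@@H]1[C@H](C)[C@H](c2cc(OC)c(OC)cc2OC)[C@@H](C)CC1=O | intermediate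
12 | (2R,3R,4S,5R,6R)-2-ethyl-3,5-dimethyl-4,6-bis(2,4,5-trimethoxyphenyl)cyclohexan-1-one (2-ethyl, 3-methyl, 4-aryl and 6-aryl cis; 5-methyl trans) | CC[C@@H]1[C@H](C)[C@H](c2cc(OC)c(OC)cc2OC)[C@@H](C)[C@H](c2cc(OC)c(OC)cc2OC)C1=O | intermediate
13 | (Z)-1-bromo-2-ethoxyethene | CCO/C=C\Br | starting material
14 | 1-[(Z)-2-ethoxyethenyl]-2-ethyl-3,5-dimethyl-4,6-bis(2,4,5-trimethoxyphenyl)cyclohexan-1-ol (ring centres as in 12; both C1 epimers) | CC[C@@H]1[C@H](C)[C@H](c2cc(OC)c(OC)cc2OC)[C@@H](C)[C@H](c2cc(OC)c(OC)cc2OC)C1(O)/C=C\OCC | intermediate (not isolated)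
15 | 2-[2-ethyl-3,5-dimethyl-4,6-bis(2,4,5-trimethoxyphenyl)cyclohexylidene]acetaldehyde (ring centres as in 12; E/Z mixture) | CC[C@@H]1[C@H](C)[C@H](c2cc(OC)c(OC)cc2OC)[C@@H](C)[C@H](c2cc(OC)c(OC)cc2OC)C1=CC=O | intermediate
16 | trimethylsilyl ether of 1,1,1-trichloro-3-[cyclohexylidene of 15]propan-2-ol (ring centres as in 12; both carbinol epimers) | CC[C@@H]1[C@H](C)[C@H](c2cc(OC)c(OC)cc2OC)[C@@H](C)[C@H](c2cc(OC)c(OC)cc2OC)C1=CC(O[Si](C)(C)C)C(Cl)(Cl)Cl | intermediate (not isolated)
17 | 2,2-dichloro-3-[(cyclohexylidene of 15)methyl]oxirane (ring centres as in 12) | CC[C@@H]1[C@H](C)[C@H](c2cc(OC)c(OC)cc2OC)[C@@H](C)[C@H](c2cc(OC)c(OC)cc2OC)C1=CC2OC2(Cl)Cl | intermediate (not isolated)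
18 | 3-[2-ethyl-3,5-dimethyl-4,6-bis(2,4,5-trimethoxyphenyl)cyclohexylidene]-2-methoxypropanoic acid (ring centres as in 12; both C2 epimers; E/Z mixture) | CC[C@@H]1[C@H](C)[C@H](c2cc(OC)c(OC)cc2OC)[C@@H](C)[C@H](c2cc(OC)c(OC)cc2OC)C1=CC(OC)C(O)=O | intermediate
19 | trichloroethene | ClC=C(Cl)Cl | starting material
20 | potassium tert-butoxide | CC(C)(C)[O-].[K+] | starting material
21 | tert-butyl 1,2-dichloroethenyl ether | CC(C)(C)OC(Cl)=CCl | intermediate (not isolated)
22 | lithium tert-butoxyethynide | [Li]C#COC(C)(C)C | intermediate (not isolated)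
23 | tert-butoxyethyne | C#COC(C)(C)C | intermediate
24 | acid chloride of 18 | CC[C@@H]1[C@H](C)[C@H](c2cc(OC)c(OC)cc2OC)[C@@H](C)[C@H](c2cc(OC)c(OC)cc2OC)C1=CC(OC)C(Cl)=O | intermediate (not isolated)
25 | 3-[cyclohexylidene of 15]-2-methoxyprop-1-en-1-one, the methoxy(vinyl)ketene (ring centres as in 12) | CC[C@@H]1[C@H](C)[C@H](c2cc(OC)c(OC)cc2OC)[C@@H](C)[C@H](c2cc(OC)c(OC)cc2OC)C1=CC(OC)=C=O | intermediate (not isolated)
26 | 3-tert-butoxy-4-methoxy-4-[(cyclohexylidene of 15)methyl]cyclobut-2-en-1-one (ring centres as in 12; both C4 epimers) | CC[C@@H]1[C@H](C)[C@H](c2cc(OC)c(OC)cc2OC)[C@@H](C)[C@H](c2cc(OC)c(OC)cc2OC)C1=CC2(OC)C(=O)C=C2OC(C)(C)C | intermediate (not isolated)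
27 | (3Z)-3-tert-butoxy-4-methoxy-5-[cyclohexylidene of 15]penta-1,3-dien-1-one, the dienylketene (ring centres as in 12) | CC[C@@H]1[C@H](C)[C@H](c2cc(OC)c(OC)cc2OC)[C@@H](C)[C@H](c2cc(OC)c(OC)cc2OC)C1=C/C(OC)=C(OC(C)(C)C)\C=C=O | intermediate (not isolated)
28 | 3-tert-butoxy-7-ethyl-4-methoxy-8,10-dimethyl-9,11-bis(2,4,5-trimethoxyphenyl)spiro[5.5]undeca-2,4-dien-1-one (7-ethyl, 8-methyl, 9-aryl and 11-aryl cis, 10-methyl trans; C1 carbonyl carbon equatorial on the face of the 10-methyl group, C5 axial) | CC[C@@H]1[C@H](C)[C@H](c2cc(OC)c(OC)cc2OC)[C@@H](C)[C@H](c2cc(OC)c(OC)cc2OC)[C@]12C=C(OC)C(OC(C)(C)C)=CC2=O | intermediate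
29 | tatanan B, 7-ethyl-1,4-dimethoxy-8,10-dimethyl-9,11-bis(2,4,5-trimethoxyphenyl)spiro[5.5]undeca-1,4-dien-3-one (same spatial arrangement as 28) | CC[C@@H]1[C@H](C)[C@H](c2cc(OC)c(OC)cc2OC)[C@@H](C)[C@H](c2cc(OC)c(OC)cc2OC)[C@]12C=C(OC)C(=O)C=C2OC | target

Total step count: 12. Longest linear sequence: 11 steps (steps 1–9, 11 and 12; step 10 prepares the ynol ether).

Steps most likely to fail

Step 11. The transient alkoxyketene may oligomerise faster than it is captured, or the amine hydrochloride may degrade the ynol ether before the cycloaddition. The fallback releases the ketene from an ester enolate and runs the cascade in two stages. It sets out from 18 (through its chloride 24): esterification with lithium 2,6-di-tert-butyl-4-methylphenoxide gives the hindered aryl ester F1. LiN(i-Pr)2 (THF, −78 °C) forms the enolate, which on warming to 0 °C in the presence of 23 expels the phenoxide (ketene formation from hindered aryl ester enolates) and gives cyclobutenone 26 in an amine-free medium. 26 is isolated and thermolysed separately in dilute toluene (80 °C), and the route is rejoined at 28.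

Step 12. The cyclohexadienyl cation may fragment by cleavage of a spiro C–C bond toward a benzylic cation, or the expelled tert-butyl cation may alkylate the electron-rich aryl rings. The fallback avoids a discrete cation and sets out from 28. The tert-butyl enol ether is cleaved (CF3CO2H, CH2Cl2, 0 °C, 1,3,5-trimethoxybenzene as trap) to the vinylogous acid F2. O-Methylation of F2 with Me3SiCHN2 (MeOH/toluene) gives 29 together with the regioisomeric 3,4-dimethoxy-2,4-dienone F3, which is separated and recycled to F2 by mild aqueous acid. The route is rejoined at 29.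

Step 6. Hydrogen may be delivered with poor facial selectivity, or the tetrasubstituted double bond may migrate on palladium before reduction. The fallback makes the delivery hydroxyl-directed and sets out from 10. Luche reduction (NaBH4, CeCl3·7H2O, MeOH, −40 °C; hydride anti to the axial 5-methyl group) gives the allylic alcohol F4. Homogeneous hydrogenation with [Ir(cod)(PCy3)(py)]PF6 (H2, CH2Cl2) adds hydrogen syn to the hydroxyl group and gives the cyclohexanol F5. Oxidation with Dess–Martin periodinane rejoins the route at 11.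

Further compounds
F1 | step 11 | 2,6-di-tert-butyl-4-methylphenyl ester of 18 | CC[C@@H]1[C@H](C)[C@H](c2cc(OC)c(OC)cc2OC)[C@@H](C)[C@H](c2cc(OC)c(OC)cc2OC)C1=CC(OC)C(=O)Oc2c(C(C)(C)C)cc(C)cc2C(C)(C)C
F2 | step 12 | 7-ethyl-3-hydroxy-4-methoxy-8,10-dimethyl-9,11-bis(2,4,5-trimethoxyphenyl)spiro[5.5]undeca-2,4-dien-1-one (vinylogous acid, one tautomer drawn) | CC[C@@H]1[C@H](C)[C@H](c2cc(OC)c(OC)cc2OC)[C@@H](C)[C@H](c2cc(OC)c(OC)cc2OC)[C@]12C=C(OC)C(O)=CC2=O
F3 | step 12 | 7-ethyl-3,4-dimethoxy-8,10-dimethyl-9,11-bis(2,4,5-trimethoxyphenyl)spiro[5.5]undeca-2,4-dien-1-one | CC[C@@H]1[C@H](C)[C@H](c2cc(OC)c(OC)cc2OC)[C@@H](C)[C@H](c2cc(OC)c(OC)cc2OC)[C@]12C=C(OC)C(OC)=CC2=O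
F4 | step 6 | 2-ethyl-3,5-dimethyl-4-(2,4,5-trimethoxyphenyl)cyclohex-2-en-1-ol (hydroxyl cis to the 5-methyl group) | CCC1=C(C)[C@H](c2cc(OC)c(OC)cc2OC)[C@@H](C)C[C@H]1O
F5 | step 6 | 2-ethyl-3,5-dimethyl-4-(2,4,5-trimethoxyphenyl)cyclohexan-1-ol (ring centres as in 11; hydroxyl cis to the 5-methyl group) | CC[C@@H]1[C@H](C)[C@H](c2cc(OC)c(OC)cc2OC)[C@@H](C)C[C@H]1O
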